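# Two-directional glycolate alkylation route to CNP0316493.1 (compound 32)

Naming used throughout: rings C and D are the syringyl rings of the core. Ring D carries unit 3 (Cα3, Cβ3, Cγ3, guaiacyl ring E). Ring C carries unit 2 (ring B), and the phenol oxygen of ring B carries unit 1 (ring A). Compound numbers 1–32 are those of the compound list.

## The problem

Compound 32 is a linear lignan oligomer of five aromatic rings in which the only rings to be built are those of the core, (7R,7'R,8S,8'S)-syringaresinol, a cis-fused 2,6-diaryl-3,7-dioxabicyclo[3.3.0]octane. Three arylglycerol β-aryl ether units hang from it through the phenol oxygens of rings C, D and B, so the work lies in three aryl ether bonds (ring C–O–Cβ2, ring D–O–Cβ3, ring B–O–Cβ1), three Cα–aryl bonds and ten stereocentres: four in the core and six in the chains (unit 1 αR,βS erythro; unit 2 αR,βR threo; unit 3 αS,βR erythro). The core centres lie six or more bonds from any chain centre and cannot steer them, so each Cβ needs its own source of chirality, whereas each Cα sits next to its Cβ and can be set from it by 1,2-induction in a ketone reduction (chelation for erythro, Felkin–Anh for threo). The fragile parts are the three benzylic carbinols para to oxygen and the two benzylic C7–O bonds of the core (both ionise under protic or Lewis acid and can be hydrogenolysed), the free phenols, and every α-aryloxy carbonyl intermediate, which can epimerise at Cβ or lose the γ-oxygen by elimination. The chains break the C2 symmetry of the core at Cα (erythro on ring D, threo on ring C) and at ring B, which alone is extended. The symmetry is not broken at Cβ: Cβ2 on the oxygen of ring C and Cβ3 on the oxygen of ring D are both R and both carry a CH2OH group, so the C2 axis runs on through both O–Cβ bonds and both Cβ–Cγ bonds. These two Cβ–Cγ bonds can therefore be made in one operation under one auxiliary.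

## Retrosynthesis

**32 ⇒ 31.** The last disconnection removes protecting groups only. In 31 seven oxygens are masked as silyl ethers: the phenols of rings A and E (triisopropylsilyl), Cγ1–O, Cγ2–O and Cγ3–O (tert-butyldimethylsilyl), and Cα1–O and Cα3–O (triethylsilyl). A silyl-only pattern is preferred to benzyl ethers, whose final hydrogenolysis would compete with three benzylic carbinols and the two benzylic ethers of the core, and to acetals, which need acid. The forward step asks only for buffered fluoride.

**31 ⇒ 30 ⇒ 21 + 28.** Cα2 is taken back to ketone 30, and the Cα2–ring B bond is cut to the N-methoxy-N-methylamide 21 and aryllithium 29, made from bromide 28. This cut is better than cutting ring B–O–Cβ1 late, because unit 1 arrives complete and stereodefined on ring B; a late etherification would have to invert a hindered carbinol between two oxygenated carbons. It removes a third of the mass and three stereocentres. The forward steps need a single addition to the amide and a Felkin–Anh reduction in which the aryloxy group on Cβ2 directs hydride to the threo carbinol; the silyl ether on Cγ2 is there so that nothing chelates.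

**21 ⇒ 20 ⇒ 19 ⇒ 15 + 18.** The ring D arm follows the same logic with the opposite demand. Cα3–O goes back to ketone 19, and the Cα3–ring E bond is cut to the C2-symmetric bis-amide 15 and Grignard reagent 18. This is where the symmetry is broken. The two amides of 15 are homotopic, so a deficit of the cheap reagent 18 gives a statistical mixture from which 19 is taken and 15 is recovered. The cheap aryl group is used for the statistical step and the valuable bromide 28 for the second, complete addition. The forward reduction must be chelation-controlled to give the erythro carbinol.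

**15 ⇒ 14 ⇒ 13 ⇒ 12.** These are functional group changes without skeletal cuts: silyl ethers back to hydroxyls (14), amides back to N-acyl oxazolidinones (13), hydroxyls back to benzyl ethers (12). The benzyl groups come with the electrophile of the key step. They are removed directly after it, when the only hydrogenolysis-sensitive bonds present are the two core ethers and no benzylic carbinol exists yet. The freed hydroxyls then assist the exchange of auxiliary for amide.

**12 ⇒ 9 + 10.** Both Cβ–Cγ bonds (Cβ2–Cγ2 and Cβ3–Cγ3) are cut at once, to bis(aryloxyacetyl) imide 9 and two molecules of benzyl chloromethyl ether 10. Two neighbouring cuts were weighed: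
- Cutting Cα–Cβ (an aldol with aryl aldehydes) would force the same aryl group and the same relative configuration on both arms, which differ in both respects.
- Cutting O–Cβ would ask a 2,6-dimethoxyphenol to substitute twice at a secondary carbon.

The Cβ–Cγ cut removes two stereocentres and leaves plain CH2 groups on the arms. It asks the forward reaction for the same facial selectivity at two remote enolates and for no selectivity between them.

**9 ⇒ 5 + 8; 8 ⇒ 6.** The two O–CH2 bonds are cut to diphenol 5 and two molecules of bromoacetyl imide 8, which is one acylation away from oxazolidinone 6. The alkylating carbon is primary and carbonyl-activated, so even a hindered phenoxide substitutes it easily. The two auxiliaries also turn any residual enantiomeric core into a diastereomer.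

**5 ⇒ 4 ⇒ 3 ⇒ 2 ⇒ 1.** The core is cut at C8–C8' and both C7–O bonds to two molecules of sinapyl alcohol 3. Oxidative dimerisation makes one C–C bond, two C–O bonds, both rings and the relative configuration of all four centres in one step, but as racemate 4, so a chiral-phase resolution to 5 follows. Alcohol 3 is two steps from syringaldehyde 1 through ester 2. This is the shortest access to the core; its price is the discarded enantiomer.

**28 ⇒ 27 ⇒ 26 ⇒ 25 ⇒ 24 ⇒ 23 + 16; 23 ⇒ 22; 18 ⇒ 17 ⇒ 16.** Unit 1 is built on ring B by the same amide–ketone–reduction sequence: Cα1–O back to ketone 26, Cα1–ring A cut to amide 25 and reagent 18, amide back to ester 24. The ring B–O–Cβ1 bond is then cut to 4-bromo-2-methoxyphenol 16 and hydroxy ester 23 (from methyl (R)-glycerate 22), joined with inversion. Unlike the core phenols, 16 has one ortho substituent and must react only once, so here the chiral pool is the shorter source of Cβ. Phenol 16 also gives silyl ether 17 and from it the Grignard reagent 18, which is prepared once as a stock solution and supplies both ring A and ring E.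

## Roads not taken

**Alternative 1: radical cascade to a core with two different phenol protecting groups.**
- Cut: C-1–C-5 and O-7–C-6 of the dioxabicyclooctane, back to the acyclic epoxy cinnamyl ether A1 (ring C as benzyl ether, ring D as silyl ether).
- Forward key step: Cp2TiCl (trivalent titanium) opens the epoxide to the C-1 radical. 5-exo addition to the cinnamyl double bond forms C-1–C-5 and the first ring. The benzylic C-6 radical is trapped by a halogen, and the alkoxide on C-8 displaces it to close the second ring, giving the differentially protected syringaresinol A2.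
- Merits: the two phenols differ from the start, so the arms can be addressed in turn with no statistical step. If the carbinol centre of A1 is made enantiopure, no resolution is needed.
- Weak points: A1 takes several steps from two different aryl building blocks and needs its own asymmetric step. The radical cyclisation and the closure at an easily ionised benzylic carbon each decide a core configuration, so core epimers are likely. The reductant is needed in excess of two equivalents. An unsymmetrical core also rules out two-directional work: steps 6–10 would be run once per arm.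
- Comparison: Alternative 1 is better at arm differentiation and absolute control. The plan adopted here sets against it a four-operation core synthesis and five two-directional steps, and pays with one resolution and one statistical addition.

**Alternative 2: succinate linchpin, double aldol and double lactonisation.**
- Cut: C-1–C-2, C-5–C-6 and both lactone C–O bonds of dilactone A5, back to the succinyl bis-imide A3, which carries two (R)-4-benzyl-2-oxooxazolidin-3-yl groups, and two molecules of aldehyde A4.
- Forward key step: the bis(boron enolate) of A3 adds twice to A4 in syn fashion. Each aldolate oxygen attacks the imide carbonyl four atoms away, which closes both γ-lactones and releases both auxiliaries.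
- Merits: all four core centres arise under auxiliary control, nothing is discarded in a resolution, and the C2 symmetry is used.
- Weak points: after the first aldol and lactonisation, the second enolisation takes place on a lactone-imide whose facial bias no longer rests on the auxiliary alone. A5 must then be reduced at both carbonyls to the bis-ether, normally through lactols with a Lewis-acid silane reduction or through a tetraol with acid-mediated ring closure, and these are the conditions under which the electron-rich benzylic C–O bonds epimerise. Debenzylation follows. The sequence delivers only 5; the chain problem is untouched.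
- Comparison: Alternative 2 is better in material economy and absolute control of the core. The adopted plan sets against it four operations from 1 with no acid-sensitive reduction, and a purity check at 9. If the resolution proved impractical on scale, A5 would be the preferred source of 5.

**Alternative 3: two identical aryl caps on a late dialdehyde.**
- Cut: Cα1–ring A and Cα3–ring E together, back to dialdehyde A6 and two molecules of aryltitanium reagent A7.
- Forward key step: A7 adds without chelation to both α-aryloxy aldehydes. Felkin–Anh control from Cβ1 and Cβ3 gives both erythro carbinols of A8. One reagent serves both ends because units 1 and 3 are locally enantiomeric (αR,βS and αS,βR).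
- Merits: two C–C bonds and two stereocentres in one late step, and rings A and E are used as the identical pieces they are. This is more convergent than the separate ketone reductions used here.
- Weak points: A6 holds two α-aryloxy aldehydes, which epimerise and eliminate the γ-oxygen far more readily than amides or ketones, and both must survive a late double oxidation. Selectivity in such additions is moderate and must hold twice. The acetonide on unit 2 must be removed with acid in the presence of three benzylic carbinols. The strategy does not say how the Cβ centres or the difference between the ring C and ring D arms arise.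
- Comparison: Alternative 3 is shorter at the end and needs no carbinol protection. The adopted plan sets against it configurationally robust amide intermediates, a free choice of erythro or threo for each ketone, and an acid-free last step.

Key step: step 7

Assumption on the resolution: the (7R,7'R,8S,8'S) enantiomer is identified after step 4 by comparing its optical rotation and circular dichroism with those recorded for the two syringaresinol enantiomers; the route does not depend on elution order.
Assumption on supply: methyl (R)-2,3-dihydroxypropanoate (22) is taken as a purchased chiral-pool ester; it is otherwise one step from its commercial acetonide.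
Remark on naming: the two amides of 15 are homotopic; the arm that reacts in step 13 is called the ring D arm.
Remark on stoichiometry: steps 3, 6 and 7 each consume two molecules of one partner (3, 8 and 10); the second molecule is entered among the reagents that add atoms.

## Route

Step 1
Reactants: 1 syringaldehyde
Product: 2 ethyl (E)-sinapate
Conditions: Ph3P=CHCO2Et, toluene, 100 °C
Reagents that add atoms: ethyl (triphenylphosphoranylidene)acetate, CCOC(=O)C=P(c1ccccc1)(c1ccccc1)c1ccccc1
Why: Wittig olefination with a stabilised ylide, which tolerates the free phenol and gives the E alkene.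

Step 2
Reactants: 2 ethyl (E)-sinapate
Product: 3 sinapyl alcohol
Conditions: i-Bu2AlH, toluene, −78 to 0 °C; aq. KNaC4H4O6
Reagents that add atoms: none
Why: 1,2-Reduction of the α,β-unsaturated ester to the allylic alcohol by i-Bu2AlH; the phenol is carried as its aluminium phenoxide and the alkene is not reduced.

Step 3
Reactants: 3 sinapyl alcohol (two molecules)
Product: 4 racemic syringaresinol
Conditions: CuSO4·5H2O (cat.), air, acetone/H2O, rt
Reagents that add atoms: sinapyl alcohol (second molecule of 3), COc1cc(/C=C/CO)cc(OC)c1O
Why: Oxidative phenol coupling of two molecules of 3: divalent copper, regenerated by air, gives the phenoxyl radical, two radicals join at C8–C8', and each quinone methide is trapped by the γ-hydroxyl of the other half to close both tetrahydrofuran rings cis-fused with both aryl groups exo. The 3,5-dimethoxy pattern blocks coupling at the ring carbons, so the β–β dimer should dominate; it forms as the racemate.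

Step 4
Reactants: 4 racemic syringaresinol
Product: 5 (7R,7'R,8S,8'S)-syringaresinol
Conditions: preparative HPLC on cellulose tris(3,5-dimethylphenylcarbamate), hexane/i-PrOH, rt
Reagents that add atoms: none
Why: Chiral-phase resolution of a racemate on a polysaccharide carbamate phase; the enantiomeric purity is checked again at 9, where a core of the wrong handedness would be a diastereomer.

Step 5
Reactants: 6 (S)-4-benzyl-2-oxazolidinone
Product: 8 (S)-4-benzyl-3-(bromoacetyl)oxazolidin-2-one, via N-lithio oxazolidinone 7 (not isolated)
Conditions: n-BuLi, THF, −78 °C; then BrCH2COBr, −78 °C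
Reagents that add atoms: bromoacetyl bromide, BrCC(Br)=O
Why: N-Acylation of a lithiated oxazolidinone by an acid bromide; the acyl bromide reacts far faster than the alkyl bromide, and the stereocentre of the auxiliary is not involved.

Step 6
Reactants: 5 (7R,7'R,8S,8'S)-syringaresinol; 8 (S)-4-benzyl-3-(bromoacetyl)oxazolidin-2-one (two molecules)
Product: 9 core bis(aryloxyacetyl) imide
Conditions: 8 (2.2 equiv), K2CO3, acetone, rt to 40 °C
Reagents that add atoms: (S)-4-benzyl-3-(bromoacetyl)oxazolidin-2-one (second molecule of 8), O=C(CBr)N1[C@@H](Cc2ccccc2)COC1=O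
Why: Twofold Williamson ether synthesis: each phenoxide of 5 displaces bromide from the primary, carbonyl-activated carbon of one molecule of 8 (SN2), a position reactive enough for a 2,6-dimethoxyphenoxide. K2CO3 is too weak to enolise the imide or to harm the core, and no stereocentre is touched.

Step 7
Reactants: 9 core bis(aryloxyacetyl) imide; 10 benzyl chloromethyl ether (two molecules)
Product: 12 C2-symmetric bis[(R)-2-aryloxy-3-(benzyloxy)propanoyl] imide, via disodium bis-enolate 11 (not isolated)
Conditions: NaN(SiMe3)2 (2.2 equiv), THF, −78 °C; then BnOCH2Cl (excess), −78 to −45 °C; aq. NH4Cl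
Reagents that add atoms: benzyl chloromethyl ether (second molecule of 10), ClCOCc1ccccc1
Why: NaN(SiMe3)2 deprotonates each aryloxyacetyl imide to the sodium-chelated (Z)-enolate, in which the cation holds the enolate oxygen and the oxazolidinone carbonyl syn; one molecule of benzyl chloromethyl ether, a highly SN2-active α-chloro ether, then alkylates each enolate carbon and forms Cβ2–Cγ2 and Cβ3–Cγ3. The closest known reaction type is the auxiliary-controlled alkylation of glycolate-type N-acyl oxazolidinone sodium enolates, together with the alkylation of oxazolidinone enolates by benzyl chloromethyl ether; here it is run in two directions on one bis-imide. No ring closes. Each new stereocentre is controlled by the (S)-4-benzyl group of its own auxiliary, which covers one enolate face so that the electrophile enters from the other and gives R at Cβ2 and at Cβ3. The step needs the same facial selectivity on both arms, which two identical auxiliaries supply, and no selectivity between the arms, which are homotopic and too far apart across the rigid core to influence each other. The sodium enolate is chosen over a chlorotitanium enolate because TiCl4 would threaten the Lewis-acid-labile benzylic ethers of the core, and the temperature is held at or below −45 °C so that the enolates do not fragment to ketenes with loss of the auxiliary.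

Step 8
Reactants: 12 C2-symmetric bis[(R)-2-aryloxy-3-(benzyloxy)propanoyl] imide
Product: 13 bis[(R)-2-aryloxy-3-hydroxypropanoyl] imide
Conditions: H2 (1 atm), 10% Pd/C, EtOAc, rt
Reagents that add atoms: none
Why: Catalytic hydrogenolysis of primary alkyl benzyl ethers; in a neutral aprotic solvent these should cleave well before the secondary benzylic ether bonds of the core, which are shielded by the bicycle and the flanking methoxy groups, so the reaction is followed and stopped at complete debenzylation. The C-benzyl groups of the auxiliaries and the Cβ centres are inert.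

Step 9
Reactants: 13 bis[(R)-2-aryloxy-3-hydroxypropanoyl] imide
Product: 14 core bis[(R)-2-aryloxy-3-hydroxy-N-methoxy-N-methylpropanamide]
Conditions: MeNH(OMe)·HCl, AlMe3, CH2Cl2, −15 to 0 °C
Reagents that add atoms: N,O-dimethylhydroxylamine hydrochloride, CNOC.Cl
Why: Aluminium amide aminolysis of an N-acyl oxazolidinone (Weinreb amide formation): each free β-hydroxyl forms an aluminium alkoxide that delivers the amide to the exocyclic carbonyl, which is why the benzyl groups were removed first. Auxiliary 6 is released and can be recovered, and the conditions are not basic enough to enolise Cβ.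

Step 10
Reactants: 14 core bis[(R)-2-aryloxy-3-hydroxy-N-methoxy-N-methylpropanamide]
Product: 15 core bis[(R)-2-aryloxy-3-(tert-butyldimethylsilyloxy)-N-methoxy-N-methylpropanamide]
Conditions: t-BuMe2SiCl, imidazole, DMF, 0 °C to rt
Reagents that add atoms: tert-butyldimethylsilyl chloride, CC(C)(C)[Si](C)(C)Cl
Why: Silyl ether formation on the two primary alcohols; the bulky, weakly basic silyl ether on Cγ does not chelate in the later reductions and is removed by fluoride at the end.

Step 11
Reactants: 16 4-bromo-2-methoxyphenol
Product: 17 (4-bromo-2-methoxyphenoxy)triisopropylsilane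
Conditions: i-Pr3SiCl, imidazole, DMF, rt
Reagents that add atoms: triisopropylsilyl chloride, CC(C)[Si](Cl)(C(C)C)C(C)C
Why: Silyl ether formation on the phenol; the triisopropylsilyl aryl ether survives magnesium insertion, Grignard, organolithium and hydride reagents and is removed by fluoride.

Step 12
Reactants: 17 (4-bromo-2-methoxyphenoxy)triisopropylsilane
Product: 18 [3-methoxy-4-(triisopropylsilyloxy)phenyl]magnesium bromide (stock solution in THF)
Conditions: Mg turnings, THF, 45 °C; solution titrated and kept under argon
Reagents that add atoms: magnesium, [Mg]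
Why: Grignard reagent formation by insertion of magnesium into the aryl–bromine bond; the bulky aryl silyl ether and the methoxy group are inert. One titrated batch is prepared and drawn on in steps 13 and 19, so the reagent is made only once.

Step 13
Reactants: 15 core bis[(R)-2-aryloxy-3-(tert-butyldimethylsilyloxy)-N-methoxy-N-methylpropanamide]; 18 [3-methoxy-4-(triisopropylsilyloxy)phenyl]magnesium bromide
Product: 19 mono-ketone (ring D arm aryl ketone and ring C arm amide)
Conditions: 18 (about 0.9 equiv, THF solution), THF, −20 to 0 °C; aq. NH4Cl
Reagents that add atoms: none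
Why: Weinreb ketone synthesis: 18 adds once to an N-methoxy-N-methylamide and the magnesium-chelated tetrahedral adduct gives the ketone only on work-up. The two amides of 15 are homotopic and react independently, so a slight deficit of 18 should give a statistical mixture from which 19 is separated and unreacted 15 is returned to the step. Aryl Grignard reagents are weak kinetic bases, so Cβ2 and Cβ3 should keep their configuration.

Step 14
Reactants: 19 mono-ketone (ring D arm aryl ketone and ring C arm amide)
Product: 20 erythro Cα3 carbinol (ring C arm still amide)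
Conditions: Zn(BH4)2, Et2O/CH2Cl2, −30 to 0 °C
Reagents that add atoms: none
Why: Chelation-controlled ketone reduction (Cram chelate model): zinc bridges the ketone oxygen and the α-aryloxy oxygen of ring D, the silyl ether on Cγ3 does not compete, and hydride enters from the face of the hydrogen on Cβ3, which gives the erythro carbinol, S at Cα3 beside R at Cβ3. The N-methoxy-N-methylamide of the other arm is not reduced by Zn(BH4)2.

Step 15
Reactants: 20 erythro Cα3 carbinol (ring C arm still amide)
Product: 21 Cα3 triethylsilyl ether of 20
Conditions: Et3SiCl, imidazole, DMF, rt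
Reagents that add atoms: triethylsilyl chloride, CC[Si](Cl)(CC)CC
Why: Silyl ether formation on the only free hydroxyl, so that no alkoxide consumes the aryllithium in step 22; chloride and imidazole are used so that no Lewis-acidic silyl triflate comes near the core.

Step 16
Reactants: 22 methyl (R)-2,3-dihydroxypropanoate
Product: 23 methyl (R)-3-(tert-butyldimethylsilyloxy)-2-hydroxypropanoate
Conditions: t-BuMe2SiCl (1 equiv), imidazole, CH2Cl2, −10 to 0 °C
Reagents that add atoms: tert-butyldimethylsilyl chloride, CC(C)(C)[Si](C)(C)Cl
Why: Selective silyl ether formation at the primary hydroxyl of a 1,2-diol; the secondary α-hydroxy ester position is less nucleophilic and stays free, and the R centre is untouched.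

Step 17
Reactants: 23 methyl (R)-3-(tert-butyldimethylsilyloxy)-2-hydroxypropanoate; 16 4-bromo-2-methoxyphenol
Product: 24 methyl (S)-2-(4-bromo-2-methoxyphenoxy)-3-(tert-butyldimethylsilyloxy)propanoate
Conditions: PPh3, DIAD, toluene, 0 °C to rt
Reagents that add atoms: none
Why: Mitsunobu etherification: the alkoxyphosphonium of the α-hydroxy ester is displaced by the phenoxide of 16 with inversion (SN2), which turns R into S at the future Cβ1. α-Hydroxy esters and phenols with a single ortho substituent are good partners, and the aryl bromide is inert.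

Step 18
Reactants: 24 methyl (S)-2-(4-bromo-2-methoxyphenoxy)-3-(tert-butyldimethylsilyloxy)propanoate
Product: 25 (S)-2-(4-bromo-2-methoxyphenoxy)-3-(tert-butyldimethylsilyloxy)-N-methoxy-N-methylpropanamide
Conditions: MeNH(OMe)·HCl, i-PrMgCl, THF, −20 to −5 °C
Reagents that add atoms: N,O-dimethylhydroxylamine hydrochloride, CNOC.Cl
Why: Aminolysis of the ester by the chloromagnesium amide formed in the flask (Weinreb amide formation); acyl substitution at −20 °C is faster than enolisation, so the S centre should be kept, and the aryl bromide does not exchange with i-PrMgCl at this temperature.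

Step 19
Reactants: 25 (S)-2-(4-bromo-2-methoxyphenoxy)-3-(tert-butyldimethylsilyloxy)-N-methoxy-N-methylpropanamide; 18 [3-methoxy-4-(triisopropylsilyloxy)phenyl]magnesium bromide
Product: 26 (S)-2-(4-bromo-2-methoxyphenoxy)-3-(tert-butyldimethylsilyloxy)-1-[3-methoxy-4-(triisopropylsilyloxy)phenyl]propan-1-one
Conditions: 18 (1.3 equiv, THF solution), THF, −20 to 0 °C; aq. NH4Cl
Reagents that add atoms: none
Why: Weinreb ketone synthesis as in step 13, here with a small excess of the stock solution of 18 because only one amide is present; the aryl bromide of ring B does not react with the Grignard reagent.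

Step 20
Reactants: 26 (S)-2-(4-bromo-2-methoxyphenoxy)-3-(tert-butyldimethylsilyloxy)-1-[3-methoxy-4-(triisopropylsilyloxy)phenyl]propan-1-one
Product: 27 (1R,2S)-2-(4-bromo-2-methoxyphenoxy)-3-(tert-butyldimethylsilyloxy)-1-[3-methoxy-4-(triisopropylsilyloxy)phenyl]propan-1-ol
Conditions: Zn(BH4)2, Et2O, −30 to 0 °C
Reagents that add atoms: none
Why: Chelation-controlled ketone reduction as in step 14: zinc is held by the ketone oxygen and the guaiacyl ether oxygen with its ortho methoxy group, hydride comes from the hydrogen face of Cβ1, and the erythro carbinol results, R at Cα1 beside S at Cβ1.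

Step 21
Reactants: 27 (1R,2S)-2-(4-bromo-2-methoxyphenoxy)-3-(tert-butyldimethylsilyloxy)-1-[3-methoxy-4-(triisopropylsilyloxy)phenyl]propan-1-ol
Product: 28 triethylsilyl ether of 27 (ring B bromide carrying protected unit 1)
Conditions: Et3SiCl, imidazole, DMF, rt
Reagents that add atoms: triethylsilyl chloride, CC[Si](Cl)(CC)CC
Why: Silyl ether formation; the carbinol must be masked before the bromine–lithium exchange.

Step 22
Reactants: 28 triethylsilyl ether of 27 (ring B bromide carrying protected unit 1); 21 Cα3 triethylsilyl ether of 20
Product: 30 Cα2 ketone (ring B joined to the ring C arm), via aryllithium 29 (not isolated)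
Conditions: 28, t-BuLi (2 equiv), THF, −78 °C; then 21, −78 to −40 °C; aq. NH4Cl
Reagents that add atoms: none
Why: Bromine–lithium exchange followed by Weinreb ketone synthesis: exchange is faster than any deprotonation at −78 °C, 29 adds to the amide of 21, the lithium-chelated tetrahedral adduct prevents a second addition, and addition outruns enolisation at Cβ2. The silyl ethers and all existing stereocentres are inert to these conditions.

Step 23
Reactants: 30 Cα2 ketone (ring B joined to the ring C arm)
Product: 31 heptasilyl ether of the target (threo carbinol at Cα2)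
Conditions: KBH(s-Bu)3, THF, −78 °C; aq. NH4Cl
Reagents that add atoms: none
Why: Felkin–Anh-controlled ketone reduction: with a bulky hydride, a potassium counter-ion that does not chelate and a non-coordinating silyl ether on Cγ2, the aryloxy group on Cβ2 lies anti to the incoming hydride, which passes the hydrogen of Cβ2 and gives the threo carbinol, R at Cα2. No other reducible group is present.

Step 24
Reactants: 31 heptasilyl ether of the target (threo carbinol at Cα2)
Product: 32 CNP0316493.1
Conditions: Bu4NF, AcOH, THF, 0 °C to rt
Reagents that add atoms: none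
Why: Fluoride-mediated cleavage of silyl ethers: buffered fluoride removes the two aryl triisopropylsilyl, three primary tert-butyldimethylsilyl and two secondary triethylsilyl ethers without acid or strong base, so the benzylic carbinols, the core ethers and the phenols para to carbinols are left alone. No stereocentre is affected.

## Compound list

1 | syringaldehyde (4-hydroxy-3,5-dimethoxybenzaldehyde) | COc1cc(C=O)cc(OC)c1O | starting material
2 | ethyl (E)-sinapate | CCOC(=O)/C=C/c1cc(OC)c(O)c(OC)c1 | intermediate
3 | sinapyl alcohol | COc1cc(/C=C/CO)cc(OC)c1O | intermediate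
4 | racemic syringaresinol (1:1 mixture of both enantiomers) | COc1cc([C@@H]2OC[C@@H]3[C@H]2CO[C@H]3c2cc(OC)c(O)c(OC)c2)cc(OC)c1O.COc1cc([C@H]2OC[C@H]3[C@@H]2CO[C@@H]3c2cc(OC)c(O)c(OC)c2)cc(OC)c1O | intermediate
5 | (7R,7'R,8S,8'S)-syringaresinol | COc1cc([C@@H]2OC[C@@H]3[C@H]2CO[C@H]3c2cc(OC)c(O)c(OC)c2)cc(OC)c1O | intermediate
6 | (S)-4-benzyl-2-oxazolidinone | O=C1N[C@@H](Cc2ccccc2)CO1 | starting material
7 | N-lithio-(S)-4-benzyl-2-oxazolidinone | [Li]N1[C@@H](Cc2ccccc2)COC1=O | intermediate (not isolated)
8 | (S)-4-benzyl-3-(bromoacetyl)oxazolidin-2-one | O=C(CBr)N1[C@@H](Cc2ccccc2)COC1=O | intermediate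
9 | core bis(aryloxyacetyl) imide: (7R,7'R,8S,8'S)-syringaresinol with both phenol oxygens carrying CH2C(=O)-[(S)-4-benzyl-2-oxooxazolidin-3-yl] | O=C(COc1c(OC)cc([C@@H]2OC[C@@H]3[C@H]2CO[C@H]3c2cc(OC)c(OCC(=O)N3[C@@H](Cc4ccccc4)COC3=O)c(OC)c2)cc1OC)N1[C@@H](Cc2ccccc2)COC1=O | intermediate
10 | benzyl chloromethyl ether | ClCOCc1ccccc1 | starting material
11 | disodium bis-(Z)-enolate of 9 | [Na+].[Na+].[O-]/C(=C\Oc1c(OC)cc([C@@H]2OC[C@@H]3[C@H]2CO[C@H]3c2cc(OC)c(O/C=C(\[O-])N3[C@@H](Cc4ccccc4)COC3=O)c(OC)c2)cc1OC)N1[C@@H](Cc2ccccc2)COC1=O | intermediate (not isolated)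
12 | C2-symmetric bis[(R)-2-aryloxy-3-(benzyloxy)propanoyl] imide of (S)-4-benzyloxazolidin-2-one on the core | O=C([C@@H](COCc5ccccc5)Oc1c(OC)cc([C@@H]2OC[C@@H]3[C@H]2CO[C@H]3c2cc(OC)c(O[C@H](COCc3ccccc3)C(=O)N3[C@@H](Cc4ccccc4)COC3=O)c(OC)c2)cc1OC)N1[C@@H](Cc2ccccc2)COC1=O | intermediate
13 | bis[(R)-2-aryloxy-3-hydroxypropanoyl] imide (12 without its two benzyl ethers) | O=C([C@@H](CO)Oc1c(OC)cc([C@@H]2OC[C@@H]3[C@H]2CO[C@H]3c2cc(OC)c(O[C@H](CO)C(=O)N3[C@@H](Cc4ccccc4)COC3=O)c(OC)c2)cc1OC)N1[C@@H](Cc2ccccc2)COC1=O | intermediate
14 | core bis[(R)-2-aryloxy-3-hydroxy-N-methoxy-N-methylpropanamide] | CON(C)C(=O)[C@@H](CO)Oc1c(OC)cc([C@@H]2OC[C@@H]3[C@H]2CO[C@H]3c2cc(OC)c(O[C@H](CO)C(=O)N(C)OC)c(OC)c2)cc1OC | intermediate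
15 | core bis[(R)-2-aryloxy-3-(tert-butyldimethylsilyloxy)-N-methoxy-N-methylpropanamide] | CON(C)C(=O)[C@@H](CO[Si](C)(C)C(C)(C)C)Oc1c(OC)cc([C@@H]2OC[C@@H]3[C@H]2CO[C@H]3c2cc(OC)c(O[C@H](CO[Si](C)(C)C(C)(C)C)C(=O)N(C)OC)c(OC)c2)cc1OC | intermediate
16 | 4-bromo-2-methoxyphenol | COc1cc(Br)ccc1O | starting material
17 | (4-bromo-2-methoxyphenoxy)triisopropylsilane | COc1cc(Br)ccc1O[Si](C(C)C)(C(C)C)C(C)C | intermediate
18 | [3-methoxy-4-(triisopropylsilyloxy)phenyl]magnesium bromide (titrated stock solution in THF) | COc1cc([Mg]Br)ccc1O[Si](C(C)C)(C(C)C)C(C)C | intermediate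
19 | mono-ketone: ring D arm (R)-2-aryloxy-3-(tert-butyldimethylsilyloxy)-1-[3-methoxy-4-(triisopropylsilyloxy)phenyl]propan-1-one, ring C arm unchanged amide | CON(C)C(=O)[C@@H](CO[Si](C)(C)C(C)(C)C)Oc1c(OC)cc([C@@H]2OC[C@@H]3[C@H]2CO[C@H]3c2cc(OC)c(O[C@H](CO[Si](C)(C)C(C)(C)C)C(=O)c3ccc(O[Si](C(C)C)(C(C)C)C(C)C)c(OC)c3)c(OC)c2)cc1OC | intermediate
20 | erythro carbinol: 19 with the ketone reduced, Cα3 S and Cβ3 R | CON(C)C(=O)[C@@H](CO[Si](C)(C)C(C)(C)C)Oc1c(OC)cc([C@@H]2OC[C@@H]3[C@H]2CO[C@H]3c2cc(OC)c(O[C@H](CO[Si](C)(C)C(C)(C)C)[C@@H](O)c3ccc(O[Si](C(C)C)(C(C)C)C(C)C)c(OC)c3)c(OC)c2)cc1OC | intermediate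
21 | Cα3 triethylsilyl ether of 20 | CON(C)C(=O)[C@@H](CO[Si](C)(C)C(C)(C)C)Oc1c(OC)cc([C@@H]2OC[C@@H]3[C@H]2CO[C@H]3c2cc(OC)c(O[C@H](CO[Si](C)(C)C(C)(C)C)[C@@H](O[Si](CC)(CC)CC)c3ccc(O[Si](C(C)C)(C(C)C)C(C)C)c(OC)c3)c(OC)c2)cc1OC | intermediate
22 | methyl (R)-2,3-dihydroxypropanoate | COC(=O)[C@H](O)CO | starting material
23 | methyl (R)-3-(tert-butyldimethylsilyloxy)-2-hydroxypropanoate | COC(=O)[C@H](O)CO[Si](C)(C)C(C)(C)C | intermediate
24 | methyl (S)-2-(4-bromo-2-methoxyphenoxy)-3-(tert-butyldimethylsilyloxy)propanoate | COC(=O)[C@@H](Oc1ccc(Br)cc1OC)CO[Si](C)(C)C(C)(C)C | intermediate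
25 | (S)-2-(4-bromo-2-methoxyphenoxy)-3-(tert-butyldimethylsilyloxy)-N-methoxy-N-methylpropanamide | CON(C)C(=O)[C@@H](Oc1ccc(Br)cc1OC)CO[Si](C)(C)C(C)(C)C | intermediate
26 | (S)-2-(4-bromo-2-methoxyphenoxy)-3-(tert-butyldimethylsilyloxy)-1-[3-methoxy-4-(triisopropylsilyloxy)phenyl]propan-1-one | COc1cc(C(=O)[C@@H](Oc2ccc(Br)cc2OC)CO[Si](C)(C)C(C)(C)C)ccc1O[Si](C(C)C)(C(C)C)C(C)C | intermediate
27 | (1R,2S)-2-(4-bromo-2-methoxyphenoxy)-3-(tert-butyldimethylsilyloxy)-1-[3-methoxy-4-(triisopropylsilyloxy)phenyl]propan-1-ol (erythro) | COc1cc([C@@H](O)[C@H](CO[Si](C)(C)C(C)(C)C)Oc2ccc(Br)cc2OC)ccc1O[Si](C(C)C)(C(C)C)C(C)C | intermediate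
28 | triethylsilyl ether of 27 (ring B bromide carrying protected unit 1) | COc1cc([C@@H](O[Si](CC)(CC)CC)[C@H](CO[Si](C)(C)C(C)(C)C)Oc2ccc(Br)cc2OC)ccc1O[Si](C(C)C)(C(C)C)C(C)C | intermediate
29 | aryllithium from 28 (lithium in place of bromine) | COc1cc([C@@H](O[Si](CC)(CC)CC)[C@H](CO[Si](C)(C)C(C)(C)C)Oc2ccc([Li])cc2OC)ccc1O[Si](C(C)C)(C(C)C)C(C)C | intermediate (not isolated)
30 | Cα2 ketone: 21 with the ring C arm amide replaced by the ketone of ring B, which carries protected unit 1 | COc1cc([C@@H](O[Si](CC)(CC)CC)[C@H](CO[Si](C)(C)C(C)(C)C)Oc2ccc(C(=O)[C@@H](CO[Si](C)(C)C(C)(C)C)Oc3c(OC)cc([C@@H]4OC[C@@H]5[C@H]4CO[C@H]5c4cc(OC)c(O[C@H](CO[Si](C)(C)C(C)(C)C)[C@@H](O[Si](CC)(CC)CC)c5ccc(O[Si](C(C)C)(C(C)C)C(C)C)c(OC)c5)c(OC)c4)cc3OC)cc2OC)ccc1O[Si](C(C)C)(C(C)C)C(C)C | intermediate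
31 | heptasilyl ether of the target: threo carbinol at Cα2 (R) free; rings A and E as triisopropylsilyl ethers, Cγ1, Cγ2, Cγ3 as tert-butyldimethylsilyl ethers, Cα1 and Cα3 as triethylsilyl ethers | COc1cc([C@@H](O[Si](CC)(CC)CC)[C@H](CO[Si](C)(C)C(C)(C)C)Oc2ccc([C@@H](O)[C@@H](CO[Si](C)(C)C(C)(C)C)Oc3c(OC)cc([C@@H]4OC[C@@H]5[C@H]4CO[C@H]5c4cc(OC)c(O[C@H](CO[Si](C)(C)C(C)(C)C)[C@@H](O[Si](CC)(CC)CC)c5ccc(O[Si](C(C)C)(C(C)C)C(C)C)c(OC)c5)c(OC)c4)cc3OC)cc2OC)ccc1O[Si](C(C)C)(C(C)C)C(C)C | intermediate
32 | CNP0316493.1: (7R,7'R,8S,8'S)-syringaresinol with an erythro (αS,βR) guaiacylglycerol unit on the ring D oxygen and a threo (αR,βR) guaiacylglycerol unit on the ring C oxygen, whose ring B oxygen carries an erythro (αR,βS) guaiacylglycerol unit | COc1cc([C@@H](O)[C@H](CO)Oc2ccc([C@@H](O)[C@@H](CO)Oc3c(OC)cc([C@@H]4OC[C@@H]5[C@H]4CO[C@H]5c4cc(OC)c(O[C@H](CO)[C@@H](O)c5ccc(O)c(OC)c5)c(OC)c4)cc3OC)cc2OC)ccc1O | target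

## Step count and least certain steps

Total step count: 24. Longest linear sequence: 15 steps from syringaldehyde (steps 1–4, 6–10, 13–15, 22–24). The side branches are step 5 (reagent 8), steps 11–12 (bromide 17 and Grignard reagent 18) and steps 16–21 (bromide 28).

**Step 7 (key step).** The most likely failure is incomplete double alkylation: the second enolate may be quenched or may fragment to a ketene before it is alkylated, because the glycolate-type sodium enolates are only stable cold and two of them must survive on one molecule. Erosion of facial selectivity on one arm is the second concern, since any leak on either arm lowers the purity of the whole. Fallback, from 5 back to 15: the Cβ centres are taken from the chiral pool instead of an enolate.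
- Methyl (S)-2,3-dihydroxypropanoate is silylated at the primary hydroxyl to methyl (S)-3-(tert-butyldimethylsilyloxy)-2-hydroxypropanoate F1.
- A double Mitsunobu etherification of 5 with F1 (PPh3, DIAD, inversion at both carbinol carbons) gives the core bis[methyl (R)-2-aryloxy-3-(tert-butyldimethylsilyloxy)propanoate] F2.
- i-PrMgCl with MeNH(OMe)·HCl converts F2 into 15.

This reserve is shorter on paper, but it depends on a 2,6-dimethoxyphenol substituting twice at a secondary carbon, where slow substitution and elimination are to be feared.

**Step 8.** Hydrogenolytic opening of the benzylic C7–O bonds of the core may compete with debenzylation, because these bonds are also benzylic ethers of electron-rich rings and differ from the benzyl ethers only in steric access. Fallback, from 9 directly to 13: 9 is enolised with TiCl4 and i-Pr2NEt and hydroxymethylated with s-trioxane and further TiCl4. This auxiliary-controlled titanium enolate reaction has the same facial sense and introduces Cγ as a free hydroxymethyl group, so no benzyl ether is ever made. It is held in reserve because TiCl4 is itself a risk for the core.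

**Step 6.** Acyl transfer may compete with alkylation: the hindered phenoxide can attack the imide carbonyl of 8 or of the product and cleave the auxiliary, and the second alkylation may lag behind the first. Fallback, from 5 back to 9: the ether bond is made first with a simple ester and the auxiliary is attached afterwards.
- 5 is alkylated with ethyl bromoacetate and K2CO3 to the diethyl bis(aryloxyacetate) F3.
- LiOH in aqueous THF gives the bis(aryloxyacetic acid) F4.
- Pivaloyl chloride and Et3N give the bis(mixed pivalic anhydride) F5.
- F5 acylates the lithiated oxazolidinone 7 to give 9.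

**Step 14 (the same concern applies to step 20).** Chelation may be incomplete, so that the open Felkin–Anh pathway leaks in and the threo epimer forms alongside. The aryloxy oxygen of ring D is a weak and hindered donor. Fallback, from 19 to 20 without new compounds: substrate control is replaced by catalyst control, using asymmetric transfer hydrogenation of the aryl ketone with RuCl[(R,R)-TsDPEN](p-cymene) in HCO2H/Et3N. By analogy with simple aryl ketones this catalyst enantiomer should deliver hydride to the face that gives S at Cα3. The medium is not basic, so Cβ3 should not epimerise.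

**Step 23.** Chelation may leak in here, or the bulky hydride may enolise the ketone; either would lower the threo selectivity or cost material by epimerisation at Cβ2 or elimination of the γ-silyloxy group. Fallback, from 30 back to 31 by inversion.
- 30 is reduced with Zn(BH4)2, as in steps 14 and 20, to the Cα2 epimer of 31 F6 (erythro).
- A Mitsunobu reaction with 4-nitrobenzoic acid, PPh3 and DIAD inverts Cα2 and gives the 4-nitrobenzoate of 31 F7.
- i-Bu2AlH at −78 °C removes the ester and gives 31.

## Further compounds

F1 | step 7 | methyl (S)-3-(tert-butyldimethylsilyloxy)-2-hydroxypropanoate | COC(=O)[C@@H](O)CO[Si](C)(C)C(C)(C)C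
F2 | step 7 | core bis[methyl (R)-2-aryloxy-3-(tert-butyldimethylsilyloxy)propanoate] | COC(=O)[C@@H](CO[Si](C)(C)C(C)(C)C)Oc1c(OC)cc([C@@H]2OC[C@@H]3[C@H]2CO[C@H]3c2cc(OC)c(O[C@H](CO[Si](C)(C)C(C)(C)C)C(=O)OC)c(OC)c2)cc1OC
F3 | step 6 | diethyl bis(aryloxyacetate) of (7R,7'R,8S,8'S)-syringaresinol | CCOC(=O)COc1c(OC)cc([C@@H]2OC[C@@H]3[C@H]2CO[C@H]3c2cc(OC)c(OCC(=O)OCC)c(OC)c2)cc1OC
F4 | step 6 | bis(aryloxyacetic acid) of (7R,7'R,8S,8'S)-syringaresinol | OC(=O)COc1c(OC)cc([C@@H]2OC[C@@H]3[C@H]2CO[C@H]3c2cc(OC)c(OCC(=O)O)c(OC)c2)cc1OC
F5 | step 6 | bis(mixed pivalic anhydride) of F4 | CC(C)(C)C(=O)OC(=O)COc1c(OC)cc([C@@H]2OC[C@@H]3[C@H]2CO[C@H]3c2cc(OC)c(OCC(=O)OC(=O)C(C)(C)C)c(OC)c2)cc1OC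
F0 | step 8 | none | none
F0 | step 14 | none | none
F6 | step 23 | Cα2 epimer of 31 (erythro, Cα2 S) | COc1cc([C@@H](O[Si](CC)(CC)CC)[C@H](CO[Si](C)(C)C(C)(C)C)Oc2ccc([C@H](O)[C@@H](CO[Si](C)(C)C(C)(C)C)Oc3c(OC)cc([C@@H]4OC[C@@H]5[C@H]4CO[C@H]5c4cc(OC)c(O[C@H](CO[Si](C)(C)C(C)(C)C)[C@@H](O[Si](CC)(CC)CC)c5ccc(O[Si](C(C)C)(C(C)C)C(C)C)c(OC)c5)c(OC)c4)cc3OC)cc2OC)ccc1O[Si](C(C)C)(C(C)C)C(C)C
F7 | step 23 | 4-nitrobenzoate of 31 (Cα2 R) | COc1cc([C@@H](O[Si](CC)(CC)CC)[C@H](CO[Si](C)(C)C(C)(C)C)Oc2ccc([C@@H](OC(=O)c6ccc(cc6)[N+](=O)[O-])[C@@H](CO[Si](C)(C)C(C)(C)C)Oc3c(OC)cc([C@@H]4OC[C@@H]5[C@H]4CO[C@H]5c4cc(OC)c(O[C@H](CO[Si](C)(C)C(C)(C)C)[C@@H](O[Si](CC)(CC)CC)c5ccc(O[Si](C(C)C)(C(C)C)C(C)C)c(OC)c5)c(OC)c4)cc3OC)cc2OC)ccc1O[Si](C(C)C)(C(C)C)C(C)C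
A1 | alternative 1 | epoxy cinnamyl ether: (S)-configured benzylic ether carbon bearing the 4-benzyloxy-3,5-dimethoxyphenyl ring, an oxiranyl group (either epimer serves, one drawn) and an (E)-3-[4-(tert-butyldimethylsilyloxy)-3,5-dimethoxyphenyl]allyloxy group | COc1cc([C@H](OC/C=C/c2cc(OC)c(O[Si](C)(C)C(C)(C)C)c(OC)c2)[C@@H]2CO2)cc(OC)c1OCc1ccccc1
A2 | alternative 1 | (7R,7'R,8S,8'S)-syringaresinol with ring C as benzyl ether and ring D as tert-butyldimethylsilyl ether | COc1cc([C@@H]2OC[C@@H]3[C@H]2CO[C@H]3c2cc(OC)c(O[Si](C)(C)C(C)(C)C)c(OC)c2)cc(OC)c1OCc1ccccc1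
A3 | alternative 2 | succinyl bis-imide of (R)-4-benzyloxazolidin-2-one | O=C(CCC(=O)N1[C@H](Cc2ccccc2)COC1=O)N1[C@H](Cc2ccccc2)COC1=O
A4 | alternative 2 | 4-(benzyloxy)-3,5-dimethoxybenzaldehyde | COc1cc(C=O)cc(OC)c1OCc1ccccc1
A5 | alternative 2 | exo,exo-2,6-bis(4-benzyloxy-3,5-dimethoxyphenyl)-3,7-dioxabicyclo[3.3.0]octane-4,8-dione | COc1cc([C@@H]2OC(=O)[C@@H]3[C@H]2C(=O)O[C@H]3c2cc(OC)c(OCc4ccccc4)c(OC)c2)cc(OC)c1OCc1ccccc1
A6 | alternative 3 | core dialdehyde: aldehyde groups in place of Cα1 and Cα3, Cγ1 and Cγ3 as tert-butyldimethylsilyl ethers, unit 2 as Cα2/Cγ2 acetonide | O=C[C@H](CO[Si](C)(C)C(C)(C)C)Oc2ccc([C@@H](OC(C)(C)OC3)[C@@H]3Oc3c(OC)cc([C@@H]4OC[C@@H]5[C@H]4CO[C@H]5c4cc(OC)c(O[C@H](CO[Si](C)(C)C(C)(C)C)C=O)c(OC)c4)cc3OC)cc2OC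
A7 | alternative 3 | [3-methoxy-4-(tert-butyldimethylsilyloxy)phenyl]titanium triisopropoxide | COc1cc([Ti](OC(C)C)(OC(C)C)OC(C)C)ccc1O[Si](C)(C)C(C)(C)C
A8 | alternative 3 | target with four tert-butyldimethylsilyl ethers (rings A and E, Cγ1, Cγ3) and the unit 2 acetonide | COc1cc([C@@H](O)[C@H](CO[Si](C)(C)C(C)(C)C)Oc2ccc([C@@H](OC(C)(C)OC3)[C@@H]3Oc3c(OC)cc([C@@H]4OC[C@@H]5[C@H]4CO[C@H]5c4cc(OC)c(O[C@H](CO[Si](C)(C)C(C)(C)C)[C@@H](O)c5ccc(O[Si](C)(C)C(C)(C)C)c(OC)c5)c(OC)c4)cc3OC)cc2OC)ccc1O[Si](C)(C)C(C)(C)C
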